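**Retrosynthetic overview**
- Target 22 comes from the 2α-acetoxy-4β,6α-diol 19 by aroylation and phenol release. Both secondary carbinols (C2, C6) arise from ketones by reductions directed by the C4 tertiary alcohol.
- The seven-membered ring is formed second, by ring-closing metathesis (C8=C9) of an allyl group on C1 and a methallyl group on C6.
- Key disconnection (C5–C6 and C1–C10 in one pot): hydroxy enone 5 + a dithiane-masked acyl anion carrying C6–C8 + allyl bromide. This sets up the 1,4-dioxygen pattern C2/C6.
- The five-membered ring is formed first: enone 5 comes from (S)-terpinen-4-ol by ozonolysis/aldol ring contraction, decarbonylation and allylic oxidation. Its carbinol carbon becomes C4 and relays every other stereocentre.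

Assumption: (S)-(+)-terpinen-4-ol is bought in high enantiomeric purity. Daucane numbering is used for all intermediates (C1 quaternary methyl carbon, C2 acetoxy carbon, C4 isopropyl carbinol, C5 ring-fusion CH, C6 aroyloxy carbon; β = face of the C1 methyl). In the SMILES of metal complexes, donor bonds are drawn as single bonds with formal charges.

**Step 1**
Reactants: 1 (S)-(+)-terpinen-4-ol
Product: 3 (R)-5-hydroxy-2-methyl-5-(propan-2-yl)cyclopent-1-ene-1-carbaldehyde, via keto aldehyde 2 (not isolated)
Conditions: O3, CH2Cl2/MeOH, −78 °C; Me2S, −78 °C to rt; then Bn2NH·CF3CO2H (30 mol%), benzene, 50 °C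
Reagents that add atoms: ozone, [O-][O+]=O
Why: Criegee ozonolysis opens the cyclohexene to keto aldehyde 2, and an amine-salt-catalysed intramolecular aldol condensation (aldehyde enamine onto the methyl ketone, then dehydration) closes the cyclopentene; the carbinol stereocentre (future C4) is not touched.

**Step 2**
Reactants: 3 (R)-5-hydroxy-2-methyl-5-(propan-2-yl)cyclopent-1-ene-1-carbaldehyde
Product: 4 (R)-3-methyl-1-(propan-2-yl)cyclopent-2-en-1-ol
Conditions: RhCl(PPh3)3 (1.1 equiv), toluene, 110 °C
Reagents that add atoms: none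
Why: Tsuji–Wilkinson decarbonylation (C–H oxidative addition to monovalent rhodium, CO extrusion, reductive elimination) replaces CHO by H with the double bond in place; no stereocentre is involved.

**Step 3**
Reactants: 4 (R)-3-methyl-1-(propan-2-yl)cyclopent-2-en-1-ol
Product: 5 (R)-4-hydroxy-2-methyl-4-(propan-2-yl)cyclopent-2-en-1-one
Conditions: dirhodium tetrakis(caprolactamate) Rh2(cap)4 (1 mol%), tBuOOH (70% in water, 5 equiv), 1,2-dichloroethane, 40 °C, no base
Reagents that add atoms: tert-butyl hydroperoxide, CC(C)(C)OO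
Why: Dirhodium-catalysed radical allylic C–H oxidation: C2 is the only ring carbon with allylic hydrogens and the peroxyl radical is taken up at C2 rather than at C5 next to the quaternary carbinol; the tertiary alcohol cannot be oxidised and base-free conditions avoid retro-aldol racemisation of 5.

**Step 4**
Reactants: 6 1,3-dithiane; 7 3-chloro-2-methylprop-1-ene
Product: 9 2-(2-methylprop-2-en-1-yl)-1,3-dithiane, via 2-lithio-1,3-dithiane 8 (not isolated)
Conditions: nBuLi, THF, −30 °C; then 7, −78 °C to 0 °C
Reagents that add atoms: none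
Why: Corey–Seebach alkylation: SN2 reaction of the sulfur-stabilised carbanion with the allylic chloride; no stereocentre is formed.

**Step 5 (key step)**
Reactants: 5 (R)-4-hydroxy-2-methyl-4-(propan-2-yl)cyclopent-2-en-1-one; 9 2-(2-methylprop-2-en-1-yl)-1,3-dithiane; 10 allyl bromide
Product: 14 2α-allyl-4β-hydroxy-2β-methyl-3β-[2-(2-methylprop-2-en-1-yl)-1,3-dithian-2-yl]-4α-(propan-2-yl)cyclopentan-1-one, via lithiated dithiane 11 (not isolated), via dithianylmagnesium bromide 12 (not isolated), via magnesium oxido enolate 13 (not isolated)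
Conditions: 9 (2.3 equiv), nBuLi (2.2 equiv), THF, −30 °C; MgBr2·OEt2, −78 °C; 5, −78 to −20 °C; then 10, HMPA, −20 to 0 °C; H2O quench
Reagents that add atoms: none
Why: Proposed new method: the first equivalent of Grignard reagent 12 turns 5 into its bromomagnesium alkoxide, which binds a second equivalent and hands the masked acyl anion to the adjacent β-carbon C5 on the oxygen face (also the face away from isopropyl), giving 1,4-addition syn to O, and the magnesium enolate is then C-allylated trans to the bulky dithiane to set quaternary C1 (methyl β, allyl α); the closest known chemistry is ligand-assisted conjugate addition of Grignard reagents to 4-oxido enones, combined with Corey–Seebach dithiane umpolung and conjugate addition–enolate alkylation.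

**Step 6**
Reactants: 14 hydroxy ketone from step 5
Product: 15 2α-allyl-2β-methyl-3β-[2-(2-methylprop-2-en-1-yl)-1,3-dithian-2-yl]-4α-(propan-2-yl)cyclopentane-1α,4β-diol
Conditions: Me4NBH(OAc)3 (5 equiv), MeCN/AcOH, −30 to 0 °C
Reagents that add atoms: none
Why: Evans–Saksena hydroxyl-directed reduction: the borohydride bound to the C4 oxygen delivers hydride to the β face of the C2 ketone, giving the trans-1,3-diol (C2–OH α).

**Step 7**
Reactants: 15 diol from step 6
Product: 16 C2 monoacetate of 15
Conditions: Ac2O, pyridine, DMAP (cat.), CH2Cl2, rt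
Reagents that add atoms: acetic anhydride, CC(=O)OC(C)=O
Why: DMAP-catalysed acetylation of the only secondary alcohol; the hindered tertiary C4 alcohol does not react at room temperature and no stereocentre changes.

**Step 8**
Reactants: 16 dienyl acetate from step 7
Product: 17 (daucane numbering) 2α-acetoxy-4β-hydroxy-dauc-8-en-6-one 6-(propane-1,3-diyl dithioketal)
Conditions: second-generation Grubbs catalyst, benzylidene[1,3-bis(2,4,6-trimethylphenyl)imidazolidin-2-ylidene]dichloro(tricyclohexylphosphine)ruthenium (10 mol%), toluene (5 mM), 80 °C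
Reagents that add atoms: none
Why: Ring-closing metathesis of the allyl and methallyl groups forms the trisubstituted cycloheptene; the trans arrangement of C1–C10 and C5–C6 from step 5 becomes the trans ring fusion.

**Step 9**
Reactants: 17 bicyclic dithioketal
Product: 18 2α-acetoxy-4β-hydroxy-dauc-8-en-6-one
Conditions: PhI(OCOCF3)2, NaHCO3, MeCN/H2O (9:1), 0 °C
Reagents that add atoms: water, O
Why: Oxidative dethioacetalisation with a hypervalent iodine reagent under buffered conditions unmasks the acyl anion equivalent as the C6 ketone without moving the β,γ double bond or epimerising C5.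

**Step 10**
Reactants: 18 bicyclic β-hydroxy ketone
Product: 19 2α-acetoxy-dauc-8-ene-4β,6α-diol
Conditions: Me4NBH(OAc)3, MeCN/AcOH, −30 °C
Reagents that add atoms: none
Why: Evans–Saksena directed reduction: in the trans-fused, ring-locked ketone the borohydride bound to the 4β-oxygen can reach only the β face of the C6 carbonyl, giving the anti-1,3-diol with the 6α-hydroxyl (6S).

**Step 11**
Reactants: 19 2α-acetoxy-dauc-8-ene-4β,6α-diol; 20 4-acetoxybenzoyl chloride
Product: 21 2α-acetoxy-4β-hydroxy-dauc-8-en-6α-yl 4-acetoxybenzoate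
Conditions: Et3N, DMAP, CH2Cl2, rt to 40 °C
Reagents that add atoms: none
Why: DMAP-catalysed acylation of the only secondary alcohol with the acid chloride; C6 keeps its configuration and the tertiary alcohol stays free.

**Step 12**
Reactants: 21 diester from step 11
Product: 22 target, (1R,2S,4R,5S,6S)-2-acetoxy-4-hydroxy-dauc-8-en-6-yl 4-hydroxybenzoate
Conditions: pyrrolidine (1.5 equiv), CH2Cl2, 0 °C
Reagents that add atoms: none
Why: Chemoselective aminolysis: the aryl acetate is far more electrophilic than the hindered alkyl acetate at C2 or the C6 aroate, so only the phenol is released.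

**Compound list**
1 | (S)-(+)-terpinen-4-ol, (1S)-4-methyl-1-(propan-2-yl)cyclohex-3-en-1-ol | CC1=CC[C@@](CC1)(C(C)C)O | starting material
2 | (S)-3-hydroxy-6-oxo-3-(propan-2-yl)heptanal | O=CC[C@](O)(C(C)C)CCC(C)=O | intermediate
3 | (R)-5-hydroxy-2-methyl-5-(propan-2-yl)cyclopent-1-ene-1-carbaldehyde | CC1=C(C=O)[C@](O)(C(C)C)CC1 | intermediate
4 | (R)-3-methyl-1-(propan-2-yl)cyclopent-2-en-1-ol | CC1=C[C@](O)(C(C)C)CC1 | intermediate
5 | (R)-4-hydroxy-2-methyl-4-(propan-2-yl)cyclopent-2-en-1-one | O=C1C[C@@](O)(C(C)C)C=C1C | intermediate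
6 | 1,3-dithiane | C1CSCSC1 | starting material
7 | 3-chloro-2-methylprop-1-ene | CC(=C)CCl | starting material
8 | 2-lithio-1,3-dithiane | [Li]C1SCCCS1 | intermediate
9 | 2-(2-methylprop-2-en-1-yl)-1,3-dithiane | CC(=C)CC1SCCCS1 | intermediate
10 | allyl bromide | C=CCBr | starting material
11 | 2-lithio-2-(2-methylprop-2-en-1-yl)-1,3-dithiane | [Li]C1(CC(C)=C)SCCCS1 | intermediate
12 | [2-(2-methylprop-2-en-1-yl)-1,3-dithian-2-yl]magnesium bromide | Br[Mg]C1(CC(C)=C)SCCCS1 | intermediate
13 | bis(bromomagnesium) oxido enolate of the conjugate adduct (C5 dithianyl β, C4 oxide β) | Br[Mg]OC1=C(C)[C@@H](C2(CC(C)=C)SCCCS2)[C@](O[Mg]Br)(C(C)C)C1 | intermediate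
14 | 2α-allyl-4β-hydroxy-2β-methyl-3β-[2-(2-methylprop-2-en-1-yl)-1,3-dithian-2-yl]-4α-(propan-2-yl)cyclopentan-1-one | O=C1C[C@@](O)(C(C)C)[C@H](C2(CC(C)=C)SCCCS2)[C@@]1(C)CC=C | intermediate
15 | corresponding cyclopentane-1α,4β-diol | O[C@H]1C[C@@](O)(C(C)C)[C@H](C2(CC(C)=C)SCCCS2)[C@@]1(C)CC=C | intermediate
16 | 1α-acetate of 15 (daucane C2 acetate) | CC(=O)O[C@H]1C[C@@](O)(C(C)C)[C@H](C2(CC(C)=C)SCCCS2)[C@@]1(C)CC=C | intermediate
17 | trans-fused 2α-acetoxy-4β-hydroxy-dauc-8-en-6-one propane-1,3-diyl dithioketal | CC(=O)O[C@H]1C[C@@](O)(C(C)C)[C@@H]2C3(SCCCS3)CC(C)=CC[C@@]12C | intermediate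
18 | 2α-acetoxy-4β-hydroxy-dauc-8-en-6-one | CC(=O)O[C@H]1C[C@@](O)(C(C)C)[C@@H]2C(=O)CC(C)=CC[C@@]12C | intermediate
19 | 2α-acetoxy-dauc-8-ene-4β,6α-diol | CC(=O)O[C@H]1C[C@@](O)(C(C)C)[C@@H]2[C@@H](O)CC(C)=CC[C@@]12C | intermediate
20 | 4-acetoxybenzoyl chloride | CC(=O)Oc1ccc(cc1)C(Cl)=O | starting material
21 | 2α-acetoxy-4β-hydroxy-dauc-8-en-6α-yl 4-acetoxybenzoate | CC(=O)O[C@H]1C[C@@](O)(C(C)C)[C@@H]2[C@@H](OC(=O)c3ccc(OC(C)=O)cc3)CC(C)=CC[C@@]12C | intermediate
22 | (1R,2S,4R,5S,6S)-2-acetoxy-4-hydroxy-dauc-8-en-6-yl 4-hydroxybenzoate | CC(=O)O[C@H]1C[C@@](O)(C(C)C)[C@@H]2[C@@H](OC(=O)c3ccc(O)cc3)CC(C)=CC[C@@]12C | target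

**Step count**
Total: 12 steps. Longest linear sequence: 11 steps (steps 1–3 and 5–12); step 4 is a one-step side branch.

**Three steps most likely to fail, with fallbacks**

Step 5. The tertiary dithianyl Grignard reagent 12 may be too bulky to add next to the quaternary carbinol, and the magnesium alkoxide of 5 or of 14 may undergo retro-aldol opening if the mixture is warmed too far. The fallback sets out from 5 and uses the much smaller parent reagent. 2-Lithio-1,3-dithiane 8 is transmetalated with MgBr2·OEt2 to (1,3-dithian-2-yl)magnesium bromide F1, which is added to 5 in the same oxido-directed way. The enolate is trapped with allyl bromide 10 to give 2α-allyl-3β-(1,3-dithian-2-yl)-4β-hydroxy-2β-methyl-4α-(propan-2-yl)cyclopentan-1-one F2. Me4NBH(OAc)3 reduces F2 to 2α-allyl-3β-(1,3-dithian-2-yl)-2β-methyl-4α-(propan-2-yl)cyclopentane-1α,4β-diol F3. Treating F3 with tBuLi (3.2 equiv, THF/HMPA, −78 to −30 °C) and then 3-bromo-2-methylprop-1-ene alkylates the dithiane carbon and comes back to the route at 15. In this variant C6–C7 is made by dithiane alkylation after the hindered C5–C6 bond is already in place.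

Step 1. Retro-aldol cleavage or β-elimination of the free β-hydroxy aldehyde 2 may outrun the ring closure. The fallback sets out from 1 and masks the alcohol first. Et3SiOTf and 2,6-lutidine give the triethylsilyl ether of terpinen-4-ol F4. Ozonolysis and the same amine-salt aldol condensation give the triethylsilyl ether of the enal F5. RhCl(PPh3)3 decarbonylation gives the triethylsilyl ether of the cyclopentenol F6, and Bu4NF in THF comes back to the route at 4.

Step 8. The dithiane sulfur may chelate and stall the ruthenium carbene. The fallback sets out from 16 and unmasks first. PhI(OCOCF3)2 with NaHCO3 gives the sulfur-free 2α-allyl-3β-(3-methylbut-3-enoyl) cyclopentyl acetate F7. Ring closure of F7 with the second-generation Hoveyda–Grubbs catalyst, dichloro[1,3-bis(2,4,6-trimethylphenyl)imidazolidin-2-ylidene](2-isopropoxybenzylidene)ruthenium, comes back to the route at 18. The reduction stays after ring closure, because only the bicyclic ketone is locked for the directed hydride delivery.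

**Further compounds**
F1 | step 5 | (1,3-dithian-2-yl)magnesium bromide | Br[Mg]C1SCCCS1
F2 | step 5 | 2α-allyl-3β-(1,3-dithian-2-yl)-4β-hydroxy-2β-methyl-4α-(propan-2-yl)cyclopentan-1-one | O=C1C[C@@](O)(C(C)C)[C@H](C2SCCCS2)[C@@]1(C)CC=C
F3 | step 5 | 2α-allyl-3β-(1,3-dithian-2-yl)-2β-methyl-4α-(propan-2-yl)cyclopentane-1α,4β-diol | O[C@H]1C[C@@](O)(C(C)C)[C@H](C2SCCCS2)[C@@]1(C)CC=C
F4 | step 1 | triethylsilyl ether of (S)-terpinen-4-ol | CC1=CC[C@@](CC1)(C(C)C)O[Si](CC)(CC)CC
F5 | step 1 | (R)-2-methyl-5-(propan-2-yl)-5-(triethylsilyloxy)cyclopent-1-ene-1-carbaldehyde | CC1=C(C=O)[C@](O[Si](CC)(CC)CC)(C(C)C)CC1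
F6 | step 1 | triethylsilyl ether of (R)-3-methyl-1-(propan-2-yl)cyclopent-2-en-1-ol | CC1=C[C@](O[Si](CC)(CC)CC)(C(C)C)CC1
F7 | step 8 | 2α-allyl-4β-hydroxy-2β-methyl-3β-(3-methylbut-3-enoyl)-4α-(propan-2-yl)cyclopentan-1α-yl acetate | CC(=O)O[C@H]1C[C@@](O)(C(C)C)[C@H](C(=O)CC(C)=C)[C@@]1(C)CC=C
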